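The C3=C4 olefin of the 2,2-dimethyl-2H-pyran ring fused to ring B is the disconnection: benzylic C4 sits on the arene carbon between the lactone oxygen and the pyran oxygen, and C3 lies next to the quaternary C2. Ring-closing olefin metathesis of an o-propenyl aryl 1,1-dimethylallyl ether closes this ring in one operation with loss of propene. Both olefin arms grow from one resorcinol oxygen (O-allyl, Claisen, isomerisation; then Pd-catalysed tert-prenylation). Closing early turns the heat-labile tertiary allyl ether into a robust chromene that survives the Ullmann coupling, para-oxygenation, lactonisation and Claisen/cross-metathesis steps that build the depsidone and both prenyl groups without protecting groups.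

Key step: step 4

Remark: the target has no stereocentre and its only ring olefin is cis by constraint, so the compound is achiral and no asymmetric step is needed. Ring A locants follow the benzoic acid numbering of 11/12 (C-1 carries the carboxyl carbon); ring B locants follow 2H-chromene numbering.

Step 1
Reactants: 1 2,4-dihydroxybenzaldehyde
Product: 2 4-(allyloxy)-2-hydroxybenzaldehyde
Conditions: allyl bromide (1.05 equiv), K2CO3 (1.0 equiv), acetone, 50 °C
Reagents that add atoms: allyl bromide, C=CCBr
Why: Williamson etherification in which the 4-OH (para to CHO, not hydrogen-bonded) is more acidic and more accessible than the chelated 2-OH, so one equivalent of base and bromide should alkylate O-4 only.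

Step 2
Reactants: 2 4-(allyloxy)-2-hydroxybenzaldehyde
Product: 4 2,4-dihydroxy-3-[(E)-prop-1-en-1-yl]benzaldehyde, via 3-allyl-2,4-dihydroxybenzaldehyde 3 (not isolated)
Conditions: degassed 1,2-dichlorobenzene, 180 °C; then [RuClH(CO)(PPh3)3] (3 mol %), 90 °C
Reagents that add atoms: none
Why: Aromatic Claisen rearrangement followed in the same pot by Ru–H olefin isomerisation, in which the CHO···HO chelate gives the C3–C4 bond double-bond character so the allyl group should migrate to C-3 between the two oxygens, and the hydride catalyst then moves the terminal olefin into conjugation to give mainly the (E)-propenyl group (its geometry is immaterial because the CH–CH3 end is expelled in step 4).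

Step 3
Reactants: 4 2,4-dihydroxy-3-[(E)-prop-1-en-1-yl]benzaldehyde
Product: 5 2-hydroxy-4-[(2-methylbut-3-en-2-yl)oxy]-3-[(E)-prop-1-en-1-yl]benzaldehyde
Conditions: tert-butyl (2-methylbut-3-en-2-yl) carbonate (1.2 equiv), Pd(PPh3)4 (2 mol %), THF, 0 °C
Reagents that add atoms: tert-butyl (2-methylbut-3-en-2-yl) carbonate, CC(C)(C=C)OC(=O)OC(C)(C)C
Why: Pd-catalysed decarboxylative allylic etherification (Tsuji–Trost type) in which the tert-butoxide released deprotonates the free 4-OH (the 2-OH stays chelated to CHO) and the phenoxide attacks the substituted terminus of the 1,1-dimethyl-π-allyl complex under kinetic control at 0 °C to give the tertiary ether.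

Step 4
Reactants: 5 2-hydroxy-4-[(2-methylbut-3-en-2-yl)oxy]-3-[(E)-prop-1-en-1-yl]benzaldehyde
Product: 6 5-hydroxy-2,2-dimethyl-2H-chromene-6-carbaldehyde
Conditions: [RuCl2(=CHPh)(H2IMes)(PCy3)] (3 mol %), CH2Cl2 (5 mM), 40 °C, Ar
Reagents that add atoms: none
Why: Ring-closing olefin metathesis: the Ru alkylidene loads on the less hindered propenyl olefin to give a benzylidene, which undergoes intramolecular [2+2] cycloaddition with the neighbouring 1,1-dimethylallyl vinyl group and cycloreversion, forming the C3=C4 bond and releasing propene, whose loss drives the reaction. The closest known reaction type is RCM of 2-alkenylphenyl allyl ethers to 2H-chromenes. The six-membered pyran is closed by alkene metathesis between the two olefin termini of a tether whose O–C2 and aryl–C4 bonds are already in place, and the new ring olefin can only be cis. No stereocentre is formed. The step needs cyclisation to win over intermolecular cross-metathesis and over [3,3] rearrangement of the tertiary allyl ether: the gem-dimethyl group at C2 and the planar aryl backbone hold the two olefins together, the allylic quaternary carbon makes the vinyl group reluctant to homodimerise, high dilution disfavours oligomers, and 40 °C is far below the temperature of the Claisen shift. The chelated phenol and the aldehyde should be tolerated by the Ru carbene.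

Step 5
Reactants: 6 5-hydroxy-2,2-dimethyl-2H-chromene-6-carbaldehyde
Product: 7 2,2-dimethyl-2H-chromene-5,6-diol
Conditions: 30 % H2O2 (1.2 equiv), NaOH (1.1 equiv), THF/H2O, 0 °C to rt, Ar; aq. HCl work-up
Reagents that add atoms: hydrogen peroxide, OO
Why: Dakin oxidation in which hydroperoxide adds to the aldehyde activated by the ortho-phenoxide, aryl migration gives the aryl formate and this is hydrolysed in situ to the catechol, while alkaline H2O2 should leave the chromene olefin untouched.

Step 6
Reactants: 8 5-bromobenzene-1,3-diol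
Product: 9 1,3-bis(allyloxy)-5-bromobenzene
Conditions: allyl bromide (2.3 equiv), K2CO3 (2.5 equiv), DMF, 50 °C
Reagents that add atoms: allyl bromide, C=CCBr
Why: Double Williamson etherification of the two equivalent phenols, with no competing site.

Step 7
Reactants: 9 1,3-bis(allyloxy)-5-bromobenzene
Product: 10 2,4-bis(allyloxy)-6-bromobenzaldehyde
Conditions: POCl3 (1.5 equiv), DMF, 0 to 80 °C; then ice-water
Reagents that add atoms: N,N-dimethylformamide, CN(C)C=O; water, O
Why: Vilsmeier–Haack formylation, which should attack the position para to one allyloxy group and ortho to the other (next to Br) instead of the more hindered position between the two alkoxy groups.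

Step 8
Reactants: 10 2,4-bis(allyloxy)-6-bromobenzaldehyde
Product: 11 2,4-bis(allyloxy)-6-bromobenzoic acid
Conditions: NaClO2, NaH2PO4, 2-methyl-2-butene, t-BuOH/H2O, rt
Reagents that add atoms: sodium chlorite, [Na+].[O-]Cl=O
Why: Pinnick oxidation of the aldehyde to the acid, with 2-methyl-2-butene trapping HOCl so that the allyl ethers and the electron-rich ring should not be chlorinated.

Step 9
Reactants: 7 2,2-dimethyl-2H-chromene-5,6-diol; 11 2,4-bis(allyloxy)-6-bromobenzoic acid
Product: 12 2,4-bis(allyloxy)-6-[(5-hydroxy-2,2-dimethyl-2H-chromen-6-yl)oxy]benzoic acid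
Conditions: 7 (1.5 equiv), CuI (10 mol %), N,N-dimethylglycine (30 mol %), Cs2CO3 (3 equiv), degassed dioxane, 90 °C; aq. HCl work-up
Reagents that add atoms: none
Why: Ullmann-type Cu-catalysed diaryl ether synthesis accelerated by the ortho-carboxylate of 11, in which the 6-OH of the catechol (one free ortho position, activated by the para pyran oxygen) should be arylated in preference to the 5-OH that is flanked by the ring-fusion carbon.

Step 10
Reactants: 12 2,4-bis(allyloxy)-6-[(5-hydroxy-2,2-dimethyl-2H-chromen-6-yl)oxy]benzoic acid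
Product: 14 2,4-bis(allyloxy)-6-[(5,8-dihydroxy-2,2-dimethyl-2H-chromen-6-yl)oxy]benzoic acid, via p-quinone acid 13 (not isolated)
Conditions: (KSO3)2NO (2.2 equiv), aq. KH2PO4, acetone, 0 °C; then aq. Na2S2O4, EtOAc, rt, Ar
Reagents that add atoms: potassium nitrosodisulfonate, [K+].[K+].[O-]S(=O)(=O)N([O])S(=O)(=O)[O-]
Why: Teuber oxidation of the only free phenol, whose para position C-8 is unsubstituted while both ortho positions are blocked, should give the 5,8-quinone, and dithionite reduction then delivers the hydroquinone carrying the last ring-B oxygen at C-8.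

Step 11
Reactants: 14 2,4-bis(allyloxy)-6-[(5,8-dihydroxy-2,2-dimethyl-2H-chromen-6-yl)oxy]benzoic acid
Product: 15 bis(O-allyl) depsidone (seven-membered lactone of 14 through the chromene 5-OH; chromene 8-OH free)
Conditions: DCC (1.2 equiv), DMAP (10 mol %), CH2Cl2 (2 mM), 0 °C to rt
Reagents that add atoms: none
Why: Carbodiimide (Steglich-type) lactonisation in which only the 5-OH ortho to the diaryl ether can reach the activated acid to close the seven-membered dioxepinone, whereas the 8-OH would need a strained meta-bridged ring and high dilution suppresses intermolecular acylation.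

Step 12
Reactants: 15 bis(O-allyl) depsidone
Product: 16 di-C-allyl depsidone (ring A 3,5-diallyl-2,4-dihydroxy; otherwise as 15)
Conditions: N,N-diethylaniline, 190 °C, Ar, sealed tube
Reagents that add atoms: none
Why: Double aromatic Claisen rearrangement in which each allyl group reaches C-3 or C-5 either by a direct ortho [3,3] shift or by an ortho shift followed by Cope migration to the para position, both paths delivering an unchanged allyl group, while the chromene and the lactone should tolerate the temperature in the weakly basic solvent.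

Step 13
Reactants: 16 di-C-allyl depsidone
Product: 17 Garcinisidone E
Conditions: [RuCl2(=CHPh)(H2IMes)(PCy3)] (5 mol %), 2-methyl-2-butene/CH2Cl2 (1:1), 35 °C
Reagents that add atoms: 2-methyl-2-butene, CC=C(C)C
Why: Olefin cross-metathesis with excess 2-methyl-2-butene should convert both terminal allyl groups into prenyl groups with loss of propene, the trisubstituted product olefins and the hindered cis chromene olefin next to a quaternary carbon being inert to further metathesis and the free phenols being tolerated.

Compound list
1 | 2,4-dihydroxybenzaldehyde | O=Cc1ccc(O)cc1O | starting material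
2 | 4-(allyloxy)-2-hydroxybenzaldehyde | O=Cc1ccc(OCC=C)cc1O | intermediate
3 | 3-allyl-2,4-dihydroxybenzaldehyde | O=Cc1ccc(O)c(CC=C)c1O | intermediate
4 | 2,4-dihydroxy-3-[(E)-prop-1-en-1-yl]benzaldehyde | O=Cc1ccc(O)c(/C=C/C)c1O | intermediate
5 | 2-hydroxy-4-[(2-methylbut-3-en-2-yl)oxy]-3-[(E)-prop-1-en-1-yl]benzaldehyde | O=Cc1ccc(OC(C)(C)C=C)c(/C=C/C)c1O | intermediate
6 | 5-hydroxy-2,2-dimethyl-2H-chromene-6-carbaldehyde | O=Cc1ccc2OC(C)(C)C=Cc2c1O | intermediate
7 | 2,2-dimethyl-2H-chromene-5,6-diol | Oc1ccc2OC(C)(C)C=Cc2c1O | intermediate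
8 | 5-bromobenzene-1,3-diol (5-bromoresorcinol) | Oc1cc(O)cc(Br)c1 | starting material
9 | 1,3-bis(allyloxy)-5-bromobenzene | C=CCOc1cc(OCC=C)cc(Br)c1 | intermediate
10 | 2,4-bis(allyloxy)-6-bromobenzaldehyde | O=Cc1c(Br)cc(OCC=C)cc1OCC=C | intermediate
11 | 2,4-bis(allyloxy)-6-bromobenzoic acid | OC(=O)c1c(Br)cc(OCC=C)cc1OCC=C | intermediate
12 | 2,4-bis(allyloxy)-6-[(5-hydroxy-2,2-dimethyl-2H-chromen-6-yl)oxy]benzoic acid | OC(=O)c1c(Oc2ccc3OC(C)(C)C=Cc3c2O)cc(OCC=C)cc1OCC=C | intermediate
13 | 2,4-bis(allyloxy)-6-[(2,2-dimethyl-5,8-dioxo-5,8-dihydro-2H-chromen-6-yl)oxy]benzoic acid (p-quinone acid) | OC(=O)c1c(OC2=CC(=O)C3=C(C=CC(C)(C)O3)C2=O)cc(OCC=C)cc1OCC=C | intermediate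
14 | 2,4-bis(allyloxy)-6-[(5,8-dihydroxy-2,2-dimethyl-2H-chromen-6-yl)oxy]benzoic acid | OC(=O)c1c(Oc2cc(O)c3OC(C)(C)C=Cc3c2O)cc(OCC=C)cc1OCC=C | intermediate
15 | bis(O-allyl) depsidone: seven-membered lactone of 14 (carboxyl esterified by the chromene 5-OH); ring A 2,4-bis(allyloxy); chromene 8-OH free | C=CCOc1cc(OCC=C)c2C(=O)Oc3c4C=CC(C)(C)Oc4c(O)cc3Oc2c1 | intermediate
16 | di-C-allyl depsidone: as 15 but ring A 3,5-diallyl-2,4-dihydroxy | C=CCc1c(O)c(CC=C)c2c(c1O)C(=O)Oc1c(cc(O)c3c1C=CC(C)(C)O3)O2 | intermediate
17 | Garcinisidone E | CC(C)=CCc1c(O)c(CC=C(C)C)c2c(c1O)C(=O)Oc1c(cc(O)c3c1C=CC(C)(C)O3)O2 | target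

Total step count: 13. Longest linear sequence: 10 steps (steps 1–5, then 9–13); steps 6–8 form the second branch.

Steps most likely to fail

Step 9. The free catechol may bind or reduce the copper catalyst, oxidise to the o-quinone under traces of air, or be arylated at the wrong hydroxyl or at both. The fallback sets out from 7 and returns at 12, replacing innate selectivity by protecting-group control. Silylation of the less hindered 6-OH (TIPSCl, imidazole, CH2Cl2, 0 °C) should give 2,2-dimethyl-6-[(triisopropylsilyl)oxy]-2H-chromen-5-ol F1. Non-basic MOM protection of the remaining 5-OH (MOMCl, i-Pr2NEt, CH2Cl2, chosen to avoid silyl migration) gives 5-(methoxymethoxy)-2,2-dimethyl-6-[(triisopropylsilyl)oxy]-2H-chromene F2. TBAF in THF then gives the monophenol 5-(methoxymethoxy)-2,2-dimethyl-2H-chromen-6-ol F3. Ullmann coupling of F3 with 11 under the step 9 conditions gives 2,4-bis(allyloxy)-6-{[5-(methoxymethoxy)-2,2-dimethyl-2H-chromen-6-yl]oxy}benzoic acid F4. Mild acid (HCl, MeOH/THF, rt) removes the MOM group and gives 12.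

Step 10. The electron-poor aryloxyquinone may suffer conjugate addition of the neighbouring carboxylate or over-oxidation, and the hydroquinone may re-oxidise in air before lactonisation. The fallback sets out from 12 and returns at 14 without passing through a quinone. Elbs persulfate oxidation (K2S2O8, aq. KOH, 0 °C to rt) attacks the para position of the phenoxide and should give the sulfate ester 2,4-bis(allyloxy)-6-{[5-hydroxy-2,2-dimethyl-8-(sulfooxy)-2H-chromen-6-yl]oxy}benzoic acid F5. Hydrolysis of F5 (dilute aq. HCl, 50 °C, Ar) gives 14.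

Step 3. The Pd catalyst may re-ionise the tertiary aryl ether, because the p-formylphenoxide is a good leaving group, and funnel it to the linear O-prenyl ether or to C-allylated material. The fallback sets out from 4 and returns at 5 by a copper route that cannot equilibrate. Cu-catalysed propargylic etherification (2-methylbut-3-yn-2-yl trifluoroacetate, CuCl2 cat., DBU, MeCN, 0 °C) of the free 4-OH should give 2-hydroxy-4-[(2-methylbut-3-yn-2-yl)oxy]-3-[(E)-prop-1-en-1-yl]benzaldehyde F6. Semi-hydrogenation of the terminal alkyne (Pb-poisoned Pd/CaCO3, quinoline, H2 1 atm, EtOAc) gives 5.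

Further compounds
F1 | step 9 | 2,2-dimethyl-6-[(triisopropylsilyl)oxy]-2H-chromen-5-ol | CC(C)[Si](C(C)C)(C(C)C)Oc1ccc2OC(C)(C)C=Cc2c1O
F2 | step 9 | 5-(methoxymethoxy)-2,2-dimethyl-6-[(triisopropylsilyl)oxy]-2H-chromene | COCOc1c(O[Si](C(C)C)(C(C)C)C(C)C)ccc2OC(C)(C)C=Cc12
F3 | step 9 | 5-(methoxymethoxy)-2,2-dimethyl-2H-chromen-6-ol | COCOc1c(O)ccc2OC(C)(C)C=Cc12
F4 | step 9 | 2,4-bis(allyloxy)-6-{[5-(methoxymethoxy)-2,2-dimethyl-2H-chromen-6-yl]oxy}benzoic acid | OC(=O)c1c(Oc2ccc3OC(C)(C)C=Cc3c2OCOC)cc(OCC=C)cc1OCC=C
F5 | step 10 | 2,4-bis(allyloxy)-6-{[5-hydroxy-2,2-dimethyl-8-(sulfooxy)-2H-chromen-6-yl]oxy}benzoic acid | OC(=O)c1c(Oc2cc(OS(=O)(=O)O)c3OC(C)(C)C=Cc3c2O)cc(OCC=C)cc1OCC=C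
F6 | step 3 | 2-hydroxy-4-[(2-methylbut-3-yn-2-yl)oxy]-3-[(E)-prop-1-en-1-yl]benzaldehyde | O=Cc1ccc(OC(C)(C)C#C)c(/C=C/C)c1O
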